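Delta spends its initiator 21 times faster than gamma, so I compared the flasks by what a mole of initiator buys, not by how fast it goes.

| setting | beta | gamma | delta |
|---|---|---|---|
| free monomer | 0.50 M | 0.50 M | 0.50 M |
| initiator | 23 mM | 23 mM | 23 mM |
| time | 4.0 h | 4.0 h | 4.0 h |
| remark | at 60 °C until 2.0 h, from then on at 90 °C |  |  |
| temperature |  | 60 °C | 90 °C |

- which flask leads in amount of monomer in chains, in percent of the free monomer charged ("all alike" within 1.5 percentage points) (beta / gamma / delta / all alike)
- how much monomer in chains is there at the end, in percent of the free monomer charged: beta
- how much monomer in chains is there at the end, in percent of the free monomer charged: gamma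
- how much monomer in chains is there at the end, in percent of the free monomer charged: delta

- a species is counted by the free monomer in it: one self-condensation product counts as two
- where a step has two of a species, its rate is k times that concentration squared, and two are used at each turn
- the constants hold at 60 °C; other temperatures follow from the activation energies and enthalpies

    initiator → 2 initiating radical (k1 = 0.601 /h, Ea1 = 102 kJ/mol)
    free monomer + initiating radical → growing radical + monomer in chains (k2 = 1.49 × 10⁷ /M/h, Ea2 = 26.0 kJ/mol)
    free monomer + growing radical → monomer in chains + growing radical, rate k3*[growing radical]*[free monomer] (k3 = 1.71 × 10⁶ /M/h, Ea3 = 49.0 kJ/mol)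
    free monomer ⇌ dormant form (K4 = 2.2, k4 = 0.980 /h, Ea4 = 114 kJ/mol, ΔH4 = −7.00 kJ/mol)
    2 free monomer → self-condensation product (k5 = 0.0605 /M/h, Ea5 = 66.0 kJ/mol)
    2 growing radical → dead chain (k6 = 7.6 × 10⁷ /M/s, Ea6 = 15.0 kJ/mol)
    (constants at 60 °C)

I kept a ledger on the initiator. Each mole gives 2 initiating radicals, and each of these puts one free monomer into chains, so a used-up charge books A = 9.20% of the monomer. Beta and delta book that, since hot initiator lives 4.77 min; gamma, after 4.0 h at 60 °C, books 8.37%.

The second entry is the growth while those radicals live. Write d, p and c for the constants of initiator decay, propagation and termination, and N for the initiator charge. Growing radicals start near 2.25 × 10⁻⁷ M and last 0.0293 s, far shorter than the initiator's 1.66 h, so I set their making equal to their loss. Their concentration then falls as the root of the initiator. Integrating p times that concentration over a whole charge gives D = 2p·sqrt(N/(dc)), which is 1.28 at 60 °C. The constants d, p and c at 90 °C each grow by the decay factor raised to their own activation energy over that of decay, so D falls to 0.963.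

Propagation reaches free monomer, not the dormant form. The equilibrium free share is 0.312 cold and 0.359 hot. But the charge starts wholly free, and that surplus relaxes at 1.43 /h cold and 45.8 /h hot. Folding it against the falling radicals adds 0.153 cold and 0.0746 hot.

So I carried the dose x, the time integral of p times growing radical times free share. It is the number of e-foldings of the pool of free monomer plus dormant form, which is pseudo-first-order in radicals. Gamma gets 0.433 and delta 0.421. Beta takes the cold part up to 2.0 h and then burns its remaining initiator at the hot rate, for 0.523.

The books close with the share in chains as one minus (one minus A) times exp(−x). I left self-condensation off, its first-order loss at the start of gamma being smaller, 0.0605 /h against 0.384 /h. That gives 46.2% for beta, 40.6% for gamma and 40.4% for delta, with beta ahead.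

The forecast said 44.8%, 38.5% and 42% in that order, with beta ahead through “a late burst”.

The flasks gave 45.0%, 39.2% and 40.2%, and beta led. The dose holds no monomer charge, so for a neighbour flask, beta with 1.2 M of free monomer and the same initiator, I kept 0.523 and changed the first entry to 3.83%. The books then close at 43.0%. That flask gave 39.7% in chains, with 17.0% as free monomer, initiator at 0%, and self-condensation product at 12.9%.

Its constants stand for no real mixture; the result is computed.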